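The data stem from a simulated flask for substances that don't exist; noise was put on by code.

The trap in a flask like this is to enter partner at its charge and let the computer carry it along, when the rate of target follows c partner as it stands at that moment, not as it was weighed in.

| flask | starting material | partner | rival reagent | temperature | remark | time |
|---|---|---|---|---|---|---|
| birch | 20 mM | 60 mM | 36 mM | 95 °C | run made earlier |  |
| maple | 20 mM | 30 mM | 36 mM | 106 °C | run made earlier |  |
| alder | 20 mM | 120 mM | 36 mM | 95 °C | run made earlier |  |
| elm | 30 mM | 60 mM | 36 mM | 106 °C | run made earlier |  |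
| Wednesday's | 20 mM | 60.0 mM (fed, over 80 min) | 36.0 mM | 100 °C | all else is in the flask from the start; the feed brings no volume worth counting | 2.0 h |
| Tuesday's | 20 mM (fed, over 80 min) | 60.0 mM | 36.0 mM | 100 °C | all else is in the flask from the start; the feed brings no volume worth counting | 2.0 h |
| Saturday's | 20 mM (fed, over 80 min) | 60.0 mM | 36.0 mM |  | the addition at 80 °C, then warmed to 100 °C; the feed brings no volume worth counting | 2.0 h |
| Friday's | 20 mM | 60.0 mM | 36.0 mM | 100 °C | everything together at the start | 2.0 h |

| run | time / min | target / % | side product / % |
|---|---|---|---|
| birch | 6.00 | 17.0 | 4.1 |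
| birch | 10.0 | 22.3 | 5.1 |
| birch | 15.0 | 25.8 | 5.9 |
| birch | 25.0 | 26.8 | 7.9 |
| birch | 40.0 | 25.6 | 9.0 |
| birch | 80.0 | 23.6 | 11.0 |
| maple | 10.0 | 13.7 | 7.3 |
| maple | 15.0 | 15.5 | 8.9 |
| maple | 25.0 | 16.4 | 11.3 |
| maple | 40.0 | 17.1 | 13.5 |
| maple | 80.0 | 17.0 | 16.4 |
| maple | 120 | 17.6 | 18.0 |
| alder | 8.00 | 35.4 | 3.9 |
| alder | 25.0 | 39.4 | 6.1 |
| alder | 40.0 | 36.1 | 6.6 |
| alder | 60.0 | 33.5 | 7.5 |
| alder | 90.0 | 32.7 | 7.2 |
| alder | 120 | 32.2 | 7.9 |
| elm | 10.0 | 22.9 | 6.7 |
| elm | 30.0 | 27.5 | 9.7 |
| elm | 60.0 | 28.3 | 12.4 |
| elm | 80.0 | 28.7 | 13.0 |
| elm | 120 | 28.2 | 14.0 |

(readings scatter by 0.3 percentage points)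

- the analysis behind the earlier runs scatters by 0.3 percentage points, standard deviation

* the best flask by share of target in target plus side product; "all alike" if 1.5 percentage points covers them all (Wednesday's / Tuesday's / Saturday's / Friday's / all alike)
* share of target in target plus side product at the end, Wednesday's
* share of target in target plus side product at the end, Tuesday's
* share of target in target plus side product at the end, Saturday's
* share of target in target plus side product at the end, Friday's

I climb the time scales from the fastest. In the opening minutes target and side product compete for starting material, and their ratio, a selectivity factor, reads 4.15 at the first reading of the birch run and 9.08 in the alder run, which has twice the partner. So the ratio rises with c partner.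

On the next rung, target stops rising: its highest reading stands at 25.0 min in the birch run and at 25.0 min in the alder run, where no reading lies between 8.00 min and that time, so I cannot place the alder peak closely. The highest birch reading stands for 5.36 mM of target against 60 mM of partner, so the target I can see does not account for the stop. I read a clock that the larger charge does not visibly lengthen.

Then comes the feed, which at 80 min is longer than that clock. The feed window, 31.2%, is the share of a steady feed delivered by the time of the highest target reading in the birch run. In Tuesday's flask, I expect what passes through partner to stay under that share of the starting material, with later arrivals finding little partner. On the slowest rung, side product creeps on in the birch run, from 7.9% at the 25.0 min reading to 11.0% at the 80.0 min reading, while target does not rise. So I place Tuesday's below Friday's.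

The forecast names Saturday's as best, with Wednesday's at 50%, Tuesday's at 73%, Saturday's at 78% and Friday's at 67%. Of Tuesday's it says “partner stays in excess and target ages less”. There I part from it, since its Tuesday's figure stands above its Friday's.

The flasks give 58.1% for Wednesday's, 52.7% for Tuesday's, 76.4% for Saturday's and 67.5% for Friday's, so Saturday's is best.

    2 rival reagent → self-condensation product (k = 0.0250 M⁻¹ s⁻¹, Ea = 65.0 kJ mol⁻¹)
    target ⇌ isomer of the product (K = 1.10, k = 0.00150 s⁻¹, Ea = 123 kJ mol⁻¹, ΔH = −87.0 kJ mol⁻¹)
    starting material + partner → target (k = 0.0160 M⁻¹ s⁻¹, Ea = 62.0 kJ mol⁻¹)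
    starting material + rival reagent → side product (k = 0.00510 M⁻¹ s⁻¹, Ea = 57.0 kJ mol⁻¹)
    partner → decomposed reagent (k = 8.30 × 10⁻⁴ s⁻¹, Ea = 101 kJ mol⁻¹)
    (constants at 100 °C)

The step from partner to decomposed reagent has the largest single effect on the gap between Saturday's and Tuesday's: 24 percentage points with it, −5 points without it. Tuesday's ends with 0.080% of its partner and 74% of its starting material left, and target plus isomer of the product come to 17.9%, under the window. A neighbour of Tuesday's flask has 14 mM of rival reagent and the same feed, so its window stays 31.2%. Computed, target plus isomer of the product in that neighbour come to 18.2%, and its share is 58.5%.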